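**Plan**
- **Cuts, in retrosynthetic order:** the tiglate O–acyl bond and C1'–H (back to a C5 acetyl group); C5–C1' (back to C5–Br); the acetate O–acyl bond and the ester O–CH3 bond, so that C3–O and the acrylate carbonyl rejoin as a γ-lactone; C3–C3a; O1–C2; the Cα–CH2 bond; and the menthyl acetal C–O bond of a furfural-derived butenolide.
- **Enabling feature:** in the dihydrobenzofuran ring (O1, C2, C3, C3a, C7a), C3 bears an acyloxy oxygen and is bonded to C3a, the carbon ortho to O1. C5, para to O1, is substituted. The acrylate carbonyl on C2 lies cis to the C3 oxygen, and that oxygen sits on the γ-carbon of the acrylate chain. C3 is therefore a masked acetal carbon of a γ-alkoxy-α-methylene-γ-butyrolactone that can alkylate its own aryl ether.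
- **Forward order:** the lactone ring comes first (furfural, γ-hydroxybutenolide, menthyl acetal). Then follow hydroxymethylation at Cα, aryl ether formation at C2 with release of the exocyclic methylene, closure of the dihydrofuran ring onto the arene, opening of the lactone to the acetoxy methyl ester, and the C5 side chain.
- **Stereochemistry:** (+)-menthol fixes the acetal carbon by crystallisation, and phenoxide adds anti to it (C2, S). The obligatory cis ring fusion copies C2 onto C3 (S) while the acetal centre is consumed. C1' (S) comes from RuCl[(S,S)-TsDPEN](p-cymene), and the E alkene comes with tigloyl chloride.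

Key step: step 6

Remark: locants O1, C2, C3, C3a, C5, C7a, C1' and Cα (acrylate α-carbon) are those of the target and denote the same atoms in every intermediate. Locants of the lactone ring are marked "lactone". "Menthyl" means (1S,2R,5S)-2-isopropyl-5-methylcyclohexyl.
Remark: acetal 4 is the enantiomer of the familiar crystalline (5R)-acetal of (−)-menthol and must therefore crystallise in the same way.

Step 1
Reactants: 1 furfural
Product: 2 5-hydroxyfuran-2(5H)-one (racemic lactol)
Conditions: O2, visible light, rose bengal disodium salt (C20H2Cl4I4Na2O5, cat.), MeOH, 0–20 °C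
Reagents that add atoms: dioxygen, O=O
Why: Dye-sensitised singlet-oxygen [4+2] photooxygenation of the furan gives an endoperoxide that methanol cleaves with loss of the formyl carbon as formate, the standard entry to the γ-hydroxybutenolide, whose lactol carbon is formed racemic and labile.

Step 2
Reactants: 2 5-hydroxyfuran-2(5H)-one; 3 (+)-menthol
Product: 4 (5S)-5-[(1S,2R,5S)-menthyloxy]furan-2(5H)-one
Conditions: neat, 100 °C; crystallisation from petroleum ether; mother liquor re-equilibrated (cat. TsOH) and recrystallised
Reagents that add atoms: (+)-menthol 3, C[C@H]1CC[C@@H]([C@H](C1)O)C(C)C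
Why: Thermal acetalisation of the pseudo-acid gives both acetal epimers, which interconvert under acid, and the (5S) epimer is collected by crystallisation, so the acetal centre is set by crystallisation-driven selection against the fixed menthyl centres.

Step 3
Reactants: 4 (5S)-5-menthyloxyfuran-2(5H)-one
Product: 6 [(3R,4S,5S)-5-menthyloxy-2-oxo-4-(phenylthio)tetrahydrofuran-3-yl]methyl acetate, via lithium aldolate 5 (not isolated)
Conditions: PhSH, n-BuLi, THF, −78 °C; 4; monomeric CH2O in THF, −78 to −40 °C; Ac2O, −40 to 0 °C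
Reagents that add atoms: thiophenol, Sc1ccccc1; formaldehyde, C=O; acetic anhydride, CC(=O)OC(C)=O; n-butyllithium, [Li]CCCC (lithium of 5 only)
Why: Tandem sulfa-Michael/aldol reaction, the stepwise equivalent of a Morita–Baylis–Hillman hydroxymethylation, in which the thiolate adds to lactone C4 anti to the menthyloxy group, the enolate takes up formaldehyde anti to the new C–S bond, and acetylation of the aldolate blocks retro-aldol cleavage, both new centres being temporary.

Step 4
Reactants: 6 the acetoxymethyl sulfide
Product: 8 [(5S)-5-menthyloxy-2-oxo-2,5-dihydrofuran-3-yl]methyl acetate, via sulfoxide 7 (not isolated)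
Conditions: mCPBA (1.0 equiv), CH2Cl2, −78 to −20 °C; NaHCO3 wash; toluene, 80 °C
Reagents that add atoms: mCPBA, O=C(OO)c1cccc(Cl)c1 (oxygen atom of 7 only; none remains in 8)
Why: Sulfide oxidation and thermal syn elimination of the β-sulfinyl lactone, which uses the acidic lactone C3–H lying cis to sulfur and restores the butenolide, now carrying the acetoxymethyl group, while the two temporary centres vanish and the acetal centre is untouched.

Step 5
Reactants: 8 the acetoxymethyl butenolide; 9 4-bromophenol
Product: 10 (4S,5S)-4-(4-bromophenoxy)-5-[(1S,2R,5S)-menthyloxy]-3-methylenedihydrofuran-2(3H)-one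
Conditions: K2CO3 (1.0 equiv), MeCN, 0 °C to rt; 8 in slight excess over 9
Reagents that add atoms: 4-bromophenol 9, Oc1ccc(Br)cc1
Why: SN2' etherification by conjugate addition–elimination, known for phenols with Morita–Baylis–Hillman-type allylic acetates, in which phenoxide attacks lactone C4 anti to the menthyloxy group (setting the future C2 as S), irreversible loss of acetate drains the otherwise unfavourable oxa-Michael equilibrium and unveils the methylene, direct displacement of acetate is not available, and slow release of a limiting amount of phenoxide restrains a second SN2' on the product.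

Step 6
Reactants: 10 the aryloxy menthyl acetal
Product: 12 (3aS,8bS)-7-bromo-3-methylene-3a,8b-dihydrofuro[3,2-b]benzofuran-2(3H)-one (cis-fused; 2S,3S and 5-bromo in target numbering), via acyloxycarbenium ion 11 (not isolated)
Conditions: BF3·OEt2 (30 mol%), 4 Å MS, CH2Cl2, −40 to 0 °C; quenched cold with Et3N
Reagents that add atoms: none
Why: Proposed new method: BF3 binds the menthyl oxygen of the acetal, menthol leaves, and the cyclic acyloxycarbenium ion 11 is attacked at C3 by the ortho carbon C3a of the aryl ether held on C2, after which loss of the arene proton rearomatises the ring and returns the acid, so the Lewis acid is needed only in catalytic amount. The closest known reaction types are the Lewis acid Friedel–Crafts arylation of γ-alkoxy- and γ-hydroxybutyrolactones (pseudo-acid derivatives) and the acid cyclisation of aryloxyacetaldehyde acetals, which normally runs on to the benzofuran; halting at the lactone-bridged dihydro stage is the untested part. The dihydrofuran ring closes in a five-membered mode that is exo to the C=O+ bond (its oxygen stays outside the new ring, inside the lactone) and endo to the arene C3a–C7a bond. C3 is controlled by C2 alone, because O1 ties the arene to one face of the planar cation, only the cis-fused bicycle is geometrically possible and the acetal centre that relayed the menthol chirality is erased; if the lactone C–O bond ionises first, the open menthyloxycarbenium ion should reach the same cis lactone through cyclisation, benzylic re-ionisation and capture by the carboxyl group. Regioselectivity needs no control, since C5 is blocked by bromine and the two ortho carbons are equivalent. Chemoselectivity is needed against ionisation or Lewis acid promoted [3,3] shift of the allylic aryl ether and against loss of H2 to give the benzofuran; the first is disfavoured because the allyl cation would carry the carbonyl group on its central carbon, and the second is restrained by the acyloxy (not alkoxy) leaving group at C3, the meta bromine, the low temperature and the cold amine quench.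

Step 7
Reactants: 12 the tricyclic lactone
Product: 14 methyl 2-[(2S,3S)-5-bromo-3-hydroxy-2,3-dihydrobenzofuran-2-yl]acrylate, via lithium carboxylate 13 (not isolated)
Conditions: LiOH (1.05 equiv), THF/H2O, 0 °C; concentrate; MeI, DMF, 0 °C to rt; extractive work-up only
Reagents that add atoms: lithium hydroxide, [Li+].[OH-]; iodomethane, CI
Why: Saponification by acyl–oxygen cleavage (hard hydroxide attacks the carbonyl, as in the hydrolysis of simple α-methylene-γ-butyrolactones) followed by SN2 O-alkylation of the carboxylate under neutral conditions, in which the C3–O and C2–O bonds are never broken, so both ring centres are retained.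

Step 8
Reactants: 14 the hydroxy ester
Product: 15 methyl 2-[(2S,3S)-3-acetoxy-5-bromo-2,3-dihydrobenzofuran-2-yl]acrylate
Conditions: Ac2O, pyridine, CH2Cl2, 0 °C to rt
Reagents that add atoms: acetic anhydride, CC(=O)OC(C)=O
Why: Standard O-acetylation with retention at C3, run with the weakly nucleophilic pyridine and without 4-(dimethylamino)pyridine so that no amine adds to the acrylate and expels the allylic aryloxide, and it removes the hydroxyl group that could relactonise.

Step 9
Reactants: 15 the bromo acetate; 16 tributyl(1-ethoxyvinyl)stannane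
Product: 18 methyl 2-[(2S,3S)-3-acetoxy-5-acetyl-2,3-dihydrobenzofuran-2-yl]acrylate, via aryl enol ether 17 (not isolated)
Conditions: 16 (1.5 equiv), Pd(P(t-Bu)3)2 (3 mol%), CsF, 1,4-dioxane, rt; then 1 M HCl, THF, 0 °C
Reagents that add atoms: tributyl(1-ethoxyvinyl)stannane 16, CCCC[Sn](CCCC)(CCCC)C(=C)OCC; water, O
Why: Stille coupling of an aryl bromide with an α-alkoxyvinylstannane under fluoride activation with a bulky electron-rich phosphine on zerovalent palladium, which runs at room temperature so that transmetalation from the excess stannane outruns Heck-type insertion into the hindered acrylate and ionisation of the allylic ether, followed by mild acid hydrolysis of the enol ether to the methyl ketone.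

Step 10
Reactants: 18 the aryl methyl ketone
Product: 19 methyl 2-[(2S,3S)-3-acetoxy-5-[(1S)-1-hydroxyethyl]-2,3-dihydrobenzofuran-2-yl]acrylate
Conditions: RuCl[(S,S)-TsDPEN](p-cymene) (1 mol%), HCO2H/Et3N (5:2), CH2Cl2, rt
Reagents that add atoms: none
Why: Noyori–Ikariya asymmetric transfer hydrogenation, in which the (S,S) catalyst delivers hydride to the Re face of aryl methyl ketones to give the (S) carbinol under pure catalyst control (the ring centres are remote), formic acid makes the reduction of this electron-rich ketone irreversible, and the outer-sphere hydride transfer spares the acrylate C=C and both esters.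

Step 11
Reactants: 19 the (S)-alcohol; 20 tigloyl chloride
Product: 21 (1S)-1-{(2S,3S)-3-acetoxy-2-[1-(methoxycarbonyl)vinyl]-2,3-dihydrobenzofuran-5-yl}ethyl (E)-2-methylbut-2-enoate (CNP0168827.2)
Conditions: pyridine, CH2Cl2, 0 °C to rt
Reagents that add atoms: tigloyl chloride 20, C/C=C(\C)C(=O)Cl
Why: Acylation of a secondary benzylic alcohol by an acid chloride, which leaves the carbinol C–O bond intact (retention at C1'), with pyridine used in place of a trialkylamine to avoid vinylketene formation and so keep the E geometry, and with acid excluded to prevent benzylic ionisation.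

**Compound list**
1 | furfural | O=Cc1ccco1 | starting material
2 | 5-hydroxyfuran-2(5H)-one (racemic) | O=C1C=CC(O)O1 | intermediate
3 | (+)-menthol, (1S,2R,5S) | C[C@H]1CC[C@@H]([C@H](C1)O)C(C)C | starting material
4 | (5S)-5-[(1S,2R,5S)-menthyloxy]furan-2(5H)-one | O=C1C=C[C@@H](O[C@H]2C[C@@H](C)CC[C@@H]2C(C)C)O1 | intermediate
5 | lithium [(3R,4S,5S)-5-menthyloxy-2-oxo-4-(phenylthio)tetrahydrofuran-3-yl]methanolate | [Li+].[O-]C[C@H]1[C@H](Sc2ccccc2)[C@@H](O[C@H]3C[C@@H](C)CC[C@@H]3C(C)C)OC1=O | intermediate
6 | [(3R,4S,5S)-5-menthyloxy-2-oxo-4-(phenylthio)tetrahydrofuran-3-yl]methyl acetate | CC(=O)OC[C@H]1[C@H](Sc2ccccc2)[C@@H](O[C@H]3C[C@@H](C)CC[C@@H]3C(C)C)OC1=O | intermediate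
7 | [(3R,4S,5S)-5-menthyloxy-2-oxo-4-(phenylsulfinyl)tetrahydrofuran-3-yl]methyl acetate (both configurations at sulfur) | CC(=O)OC[C@H]1[C@H](S(=O)c2ccccc2)[C@@H](O[C@H]3C[C@@H](C)CC[C@@H]3C(C)C)OC1=O | intermediate
8 | [(5S)-5-menthyloxy-2-oxo-2,5-dihydrofuran-3-yl]methyl acetate | CC(=O)OCC1=C[C@@H](O[C@H]2C[C@@H](C)CC[C@@H]2C(C)C)OC1=O | intermediate
9 | 4-bromophenol | Oc1ccc(Br)cc1 | starting material
10 | (4S,5S)-4-(4-bromophenoxy)-5-[(1S,2R,5S)-menthyloxy]-3-methylenedihydrofuran-2(3H)-one | C=C1[C@H](Oc2ccc(Br)cc2)[C@@H](O[C@H]3C[C@@H](C)CC[C@@H]3C(C)C)OC1=O | intermediate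
11 | (4S)-4-(4-bromophenoxy)-3-methylene-2-oxo-3,4-dihydro-2H-furan-1-ium (acyloxycarbenium ion) | C=C1[C@H](Oc2ccc(Br)cc2)C=[O+]C1=O | intermediate
12 | (3aS,8bS)-7-bromo-3-methylene-3a,8b-dihydrofuro[3,2-b]benzofuran-2(3H)-one | C=C(C3=O)[C@@H]1Oc2ccc(Br)cc2[C@@H]1O3 | intermediate
13 | lithium 2-[(2S,3S)-5-bromo-3-hydroxy-2,3-dihydrobenzofuran-2-yl]acrylate | [Li+].[O-]C(=O)C(=C)[C@@H]1Oc2ccc(Br)cc2[C@@H]1O | intermediate
14 | methyl 2-[(2S,3S)-5-bromo-3-hydroxy-2,3-dihydrobenzofuran-2-yl]acrylate | C=C(C(=O)OC)[C@@H]1Oc2ccc(Br)cc2[C@@H]1O | intermediate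
15 | methyl 2-[(2S,3S)-3-acetoxy-5-bromo-2,3-dihydrobenzofuran-2-yl]acrylate | C=C(C(=O)OC)[C@@H]1Oc2ccc(Br)cc2[C@@H]1OC(C)=O | intermediate
16 | tributyl(1-ethoxyvinyl)stannane | CCCC[Sn](CCCC)(CCCC)C(=C)OCC | starting material
17 | methyl 2-[(2S,3S)-3-acetoxy-5-(1-ethoxyvinyl)-2,3-dihydrobenzofuran-2-yl]acrylate | C=C(C(=O)OC)[C@@H]1Oc2ccc(C(=C)OCC)cc2[C@@H]1OC(C)=O | intermediate
18 | methyl 2-[(2S,3S)-3-acetoxy-5-acetyl-2,3-dihydrobenzofuran-2-yl]acrylate | C=C(C(=O)OC)[C@@H]1Oc2ccc(C(C)=O)cc2[C@@H]1OC(C)=O | intermediate
19 | methyl 2-[(2S,3S)-3-acetoxy-5-[(1S)-1-hydroxyethyl]-2,3-dihydrobenzofuran-2-yl]acrylate | C=C(C(=O)OC)[C@@H]1Oc2ccc([C@H](C)O)cc2[C@@H]1OC(C)=O | intermediate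
20 | tigloyl chloride, (E)-2-methylbut-2-enoyl chloride | C/C=C(\C)C(=O)Cl | starting material
21 | (1S)-1-{(2S,3S)-3-acetoxy-2-[1-(methoxycarbonyl)vinyl]-2,3-dihydrobenzofuran-5-yl}ethyl (E)-2-methylbut-2-enoate | C=C(C(=O)OC)[C@@H]1Oc2ccc([C@H](C)OC(=O)/C(C)=C/C)cc2[C@@H]1OC(C)=O | target

Total step count: 11. Longest linear sequence: 11 steps (1 to 21).

**Steps most likely to fail**

**1. Step 6.**
- *What may go wrong:* Ionisation of the acetal may be too slow next to two electron-withdrawing neighbours. The bromine-deactivated arene may fail to capture the cation before a proton is lost from C2. The Lewis acid may trigger a [3,3] shift of the allyl aryl ether onto the exocyclic methylene. The product may re-ionise at C3 and aromatise.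
- *Fallback:* The same C3–C3a bond is made with inverted polarity, using known reaction types. It sets out from 8 and comes back at 14.
- The etherification of step 5 is run with commercial 4-bromo-2-iodophenol to give (4S,5S)-4-(4-bromo-2-iodophenoxy)-5-[(1S,2R,5S)-menthyloxy]-3-methylenedihydrofuran-2(3H)-one F1.
- Aqueous trifluoroacetic acid hydrolyses the menthyl acetal to the lactol (4S)-4-(4-bromo-2-iodophenoxy)-5-hydroxy-3-methylenedihydrofuran-2(3H)-one F2.
- KHCO3 and MeI in DMF at 0 °C alkylate the ring-opened carboxylate form to give methyl (3S)-3-(4-bromo-2-iodophenoxy)-2-methylene-4-oxobutanoate F3.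
- An intramolecular Nozaki–Hiyama–Kishi reaction (CrCl2, cat. NiCl2, DMF, rt) selects the carbon–iodine bond over the carbon–bromine bond and adds the aryl group to the aldehyde.
- The facial outcome at C3 is not secured by the substrate, so the cis alcohol 14 would have to be separated from its C3 epimer before the route continues with step 8.

**2. Step 5.**
- *What may go wrong:* Phenoxide may re-attack the product at the exocyclic methylene and carry it on to the linear, more conjugated aryloxymethyl isomer. The adduct enolate may revert faster than it loses acetate. The base may epimerise the acetal carbon through the dienolate.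
- *Fallback:* The anionic leaving group is replaced by a neutral amine held in an isolable quaternary salt (SN2 then SN2', as established for Morita–Baylis–Hillman bromides with oxygen nucleophiles). It sets out from 5 and comes back at 10.
- The aldolate 5 is quenched with NH4Cl instead of Ac2O to give (3R,4S,5S)-3-(hydroxymethyl)-5-menthyloxy-4-(phenylthio)dihydrofuran-2(3H)-one F4.
- mCPBA gives (3R,4S,5S)-3-(hydroxymethyl)-5-menthyloxy-4-(phenylsulfinyl)dihydrofuran-2(3H)-one F5, which on warming in toluene eliminates to (5S)-3-(hydroxymethyl)-5-menthyloxyfuran-2(5H)-one F6.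
- Appel bromination (CBr4, PPh3, CH2Cl2, 0 °C) gives (5S)-3-(bromomethyl)-5-menthyloxyfuran-2(5H)-one F7.
- 1,4-Diazabicyclo[2.2.2]octane in THF displaces bromide to give 1-{[(5S)-5-menthyloxy-2-oxo-2,5-dihydrofuran-3-yl]methyl}-4-aza-1-azoniabicyclo[2.2.2]octane bromide F8.
- 9 with K2CO3 then attacks lactone C4 anti to the menthyloxy group and expels the amine, giving 10.

**3. Step 7.**
- *What may go wrong:* Hydroxide may add to the exocyclic methylene and expel the aryloxide, opening the dihydrofuran ring. Base may induce anti elimination across C2–C3. The hydroxy ester may close back to the lactone before it is acetylated.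
- *Fallback:* The methylene is masked as a sulfide and restored by sulfoxide elimination, both classical operations on α-methylene lactones. It sets out from 12 and comes back at 15.
- Thiophenol with catalytic Et3N (CH2Cl2, 0 °C), where the thiol protonates the adduct enolate at once, gives (3aS,8bS)-7-bromo-3-[(phenylthio)methyl]-3a,8b-dihydrofuro[3,2-b]benzofuran-2(3H)-one F9. Either configuration at the new α-carbon serves.
- LiOH gives lithium 2-[(2S,3S)-5-bromo-3-hydroxy-2,3-dihydrobenzofuran-2-yl]-3-(phenylthio)propanoate F10.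
- MeI in DMF gives methyl 2-[(2S,3S)-5-bromo-3-hydroxy-2,3-dihydrobenzofuran-2-yl]-3-(phenylthio)propanoate F11, which is acetylated without purification (Ac2O, pyridine) to methyl 2-[(2S,3S)-3-acetoxy-5-bromo-2,3-dihydrobenzofuran-2-yl]-3-(phenylthio)propanoate F12.
- mCPBA gives methyl 2-[(2S,3S)-3-acetoxy-5-bromo-2,3-dihydrobenzofuran-2-yl]-3-(phenylsulfinyl)propanoate F13, whose thermal syn elimination in toluene restores the acrylate and delivers 15.

**Further compounds**
F1 | step 6 | (4S,5S)-4-(4-bromo-2-iodophenoxy)-5-[(1S,2R,5S)-menthyloxy]-3-methylenedihydrofuran-2(3H)-one | C=C1[C@H](Oc2ccc(Br)cc2I)[C@@H](O[C@H]3C[C@@H](C)CC[C@@H]3C(C)C)OC1=O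
F2 | step 6 | (4S)-4-(4-bromo-2-iodophenoxy)-5-hydroxy-3-methylenedihydrofuran-2(3H)-one (both lactol epimers) | C=C1[C@H](Oc2ccc(Br)cc2I)C(O)OC1=O
F3 | step 6 | methyl (3S)-3-(4-bromo-2-iodophenoxy)-2-methylene-4-oxobutanoate | C=C(C(=O)OC)[C@H](Oc1ccc(Br)cc1I)C=O
F4 | step 5 | (3R,4S,5S)-3-(hydroxymethyl)-5-menthyloxy-4-(phenylthio)dihydrofuran-2(3H)-one | OC[C@H]1[C@H](Sc2ccccc2)[C@@H](O[C@H]3C[C@@H](C)CC[C@@H]3C(C)C)OC1=O
F5 | step 5 | (3R,4S,5S)-3-(hydroxymethyl)-5-menthyloxy-4-(phenylsulfinyl)dihydrofuran-2(3H)-one (both configurations at sulfur) | OC[C@H]1[C@H](S(=O)c2ccccc2)[C@@H](O[C@H]3C[C@@H](C)CC[C@@H]3C(C)C)OC1=O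
F6 | step 5 | (5S)-3-(hydroxymethyl)-5-menthyloxyfuran-2(5H)-one | OCC1=C[C@@H](O[C@H]2C[C@@H](C)CC[C@@H]2C(C)C)OC1=O
F7 | step 5 | (5S)-3-(bromomethyl)-5-menthyloxyfuran-2(5H)-one | BrCC1=C[C@@H](O[C@H]2C[C@@H](C)CC[C@@H]2C(C)C)OC1=O
F8 | step 5 | 1-{[(5S)-5-menthyloxy-2-oxo-2,5-dihydrofuran-3-yl]methyl}-4-aza-1-azoniabicyclo[2.2.2]octane bromide | [Br-].C1C[N+]2(CCN1CC2)CC3=C[C@@H](O[C@H]4C[C@@H](C)CC[C@@H]4C(C)C)OC3=O
F9 | step 7 | (3aS,8bS)-7-bromo-3-[(phenylthio)methyl]-3a,8b-dihydrofuro[3,2-b]benzofuran-2(3H)-one (α-carbon unassigned) | c4ccccc4SCC(C3=O)[C@@H]1Oc2ccc(Br)cc2[C@@H]1O3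
F10 | step 7 | lithium 2-[(2S,3S)-5-bromo-3-hydroxy-2,3-dihydrobenzofuran-2-yl]-3-(phenylthio)propanoate | [Li+].[O-]C(=O)C(CSc4ccccc4)[C@@H]1Oc2ccc(Br)cc2[C@@H]1O
F11 | step 7 | methyl 2-[(2S,3S)-5-bromo-3-hydroxy-2,3-dihydrobenzofuran-2-yl]-3-(phenylthio)propanoate | COC(=O)C(CSc4ccccc4)[C@@H]1Oc2ccc(Br)cc2[C@@H]1O
F12 | step 7 | methyl 2-[(2S,3S)-3-acetoxy-5-bromo-2,3-dihydrobenzofuran-2-yl]-3-(phenylthio)propanoate | COC(=O)C(CSc4ccccc4)[C@@H]1Oc2ccc(Br)cc2[C@@H]1OC(C)=O
F13 | step 7 | methyl 2-[(2S,3S)-3-acetoxy-5-bromo-2,3-dihydrobenzofuran-2-yl]-3-(phenylsulfinyl)propanoate | COC(=O)C(CS(=O)c4ccccc4)[C@@H]1Oc2ccc(Br)cc2[C@@H]1OC(C)=O
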